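**Strategy.** The plan disconnects the C2–C3 bond of the dihydropyran ring of the chroman, between the O-bearing benzylic carbon and the isopropyl-bearing carbon. The key step condenses a C-prenylated phlorisovalerophenone, whose only free phenol lies para to the ketone, with threefold-symmetric 2,4,6-trimethoxybenzene-1,3,5-tricarbaldehyde under a chiral Brønsted acid. The aryloxocarbenium ion formed is captured by the prenyl alkene (oxonium-ene cyclization), which closes the pyran ring, sets both stereocentres trans and leaves an isopropenyl group. It exploits that C4, C3 and the isopropyl group together are a prenyl unit ortho to the ring oxygen O1. Hydrogenation and global deprotection finish the synthesis.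

Key step: step 5

Remarks and assumptions
- Chroman numbering is used throughout: O1, C2 (aryl-bearing), C3 (isopropyl-bearing), C4 (CH2). The target is (2R,3S), 2,3-trans.
- Compound 8 is taken as commercially available (it is sold as a monomer for framework materials).
- Assumption: the sense of induction of the chiral acid in step 5 cannot be predicted with certainty. The (S)-acid is written; its mirror image would be used if the cyclization delivers the enantiomeric series.

Step 1
Reactants: 1 phloroglucinol; 2 3-methylbutanoyl chloride
Product: 3 1-(2,4,6-trihydroxyphenyl)-3-methylbutan-1-one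
Conditions: AlCl3 (3.5 equiv), PhNO2, 60 °C; aq. HCl work-up
Reagents that add atoms: none
Why: Friedel–Crafts C-acylation of the symmetric, highly activated arene should stop at the monoketone because the aluminium chelate of the product is deactivated.

Step 2
Reactants: 3 1-(2,4,6-trihydroxyphenyl)-3-methylbutan-1-one; 4 1-bromo-3-methylbut-2-ene
Product: 5 3-methyl-1-[2,4,6-trihydroxy-3-(3-methylbut-2-en-1-yl)phenyl]butan-1-one
Conditions: 4 (0.9 equiv), 10% aq. KOH, 0 °C
Reagents that add atoms: none
Why: In water the phenoxide of an acylphloroglucinol is alkylated at carbon (C-prenylation as in hop acid chemistry); the two free ring positions are equivalent and a deficit of bromide limits double alkylation.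

Step 3
Reactants: 5 3-methyl-1-[2,4,6-trihydroxy-3-(3-methylbut-2-en-1-yl)phenyl]butan-1-one
Product: 6 1-[2,4,6-triacetoxy-3-(3-methylbut-2-en-1-yl)phenyl]-3-methylbutan-1-one
Conditions: Ac2O, pyridine, DMAP (cat.), CH2Cl2, 0 °C to rt
Reagents that add atoms: acetic anhydride CC(=O)OC(C)=O
Why: DMAP-catalysed O-acetylation should esterify all three phenols, including the two hydrogen-bonded ones.

Step 4
Reactants: 6 1-[2,4,6-triacetoxy-3-(3-methylbut-2-en-1-yl)phenyl]-3-methylbutan-1-one
Product: 7 1-[2,6-diacetoxy-4-hydroxy-3-(3-methylbut-2-en-1-yl)phenyl]-3-methylbutan-1-one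
Conditions: PhSH (1.1 equiv), imidazole (0.3 equiv), NMP, 0 °C
Reagents that add atoms: none
Why: Thiolate transesterification should remove selectively the acetate para to the ketone, which has the best phenoxide leaving group and is not shielded by the acyl group, as known for the 7-acetate of peracetylated flavonoids.

Step 5
Reactants: 7 1-[2,6-diacetoxy-4-hydroxy-3-(3-methylbut-2-en-1-yl)phenyl]-3-methylbutan-1-one; 8 2,4,6-trimethoxybenzene-1,3,5-tricarbaldehyde
Product: 10 (2R,3S)-5,7-diacetoxy-2-(3,5-diformyl-2,4,6-trimethoxyphenyl)-6-(3-methylbutanoyl)-3-(prop-1-en-2-yl)chroman, via aryloxocarbenium ion 9 (not isolated)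
Conditions: 8 (3 equiv), (S)-3,3'-bis(2,4,6-triisopropylphenyl)-1,1'-binaphthyl-2,2'-diyl N-triflylphosphoramide (10 mol %), 5 Å molecular sieves, toluene, −30 °C
Reagents that add atoms: none
Why: Proposed new method: the acid condenses the only free phenol of 7 with one of the three equivalent formyl groups of 8 to give the aryloxocarbenium ion 9, whose carbon is attacked by the less substituted carbon of the prenyl C=C, and the developing tertiary cation loses a methyl proton to the chiral anion (oxonium-ene, a Prins-type cyclization), so that water is the only by-product. The closest known reaction types are the Lewis acid catalysed oxonium-ene cyclization of alkenols with aldehydes and the chiral-acid catalysed asymmetric Prins and carbonyl-ene cyclizations, whereas a catalytic enantioselective version of this oxonium-ene mode has not been shown. The dihydropyran ring closes by forming the C2–C3 bond in the 6-exo-trig mode with respect to the alkene (endo with respect to the C=O+ bond), the 7-endo alternative being excluded because it would need a secondary cation. The trans relation of C2 and C3 should follow from a chair-like transition state with the aryl group and the isopropylidene unit pseudo-equatorial and is also the more stable arrangement, while the absolute configuration at C3 is fixed by the chiral counter-anion, which shields one face of the alkene in the contact ion pair. The step needs O-alkylation of one defined phenol instead of ring C-alkylation, no capture of the tertiary cation and no acid-induced closure of the prenyl group onto the phenol: the two acetates leave a single free OH and deactivate the arene, the methyl ethers of 8 remove every internal nucleophile, and low temperature with excess aldehyde favours carbonyl activation over alkene protonation.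

Step 6
Reactants: 10 (2R,3S)-5,7-diacetoxy-2-(3,5-diformyl-2,4,6-trimethoxyphenyl)-6-(3-methylbutanoyl)-3-(prop-1-en-2-yl)chroman
Product: 11 (2R,3S)-5,7-diacetoxy-2-(3,5-diformyl-2,4,6-trimethoxyphenyl)-3-isopropyl-6-(3-methylbutanoyl)chroman
Conditions: H2 (1 atm), RhCl(PPh3)3 (5 mol %), toluene/EtOH, rt
Reagents that add atoms: none
Why: Homogeneous hydrogenation with RhCl(PPh3)3 should saturate the unhindered 1,1-disubstituted alkene and leave the aryl aldehydes, the ketone, the acetates and the benzylic C–O bond untouched; no stereocentre is formed or touched.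

Step 7
Reactants: 11 (2R,3S)-5,7-diacetoxy-2-(3,5-diformyl-2,4,6-trimethoxyphenyl)-3-isopropyl-6-(3-methylbutanoyl)chroman
Product: 13 5-[(2R,3S)-5,7-dihydroxy-6-(3-methylbutanoyl)-3-(propan-2-yl)-3,4-dihydro-2H-chromen-2-yl]-2,4,6-trihydroxybenzene-1,3-dicarbaldehyde, via diacetate 12 (not isolated)
Conditions: BBr3 (12 equiv), CH2Cl2, −78 °C to 0 °C; then MeOH, 0 °C to 40 °C
Reagents that add atoms: none
Why: BBr3 should cleave the three aryl methyl ethers (Lewis acid mediated ether cleavage, each next to a formyl group) and the HBr/MeOH formed on quenching should transesterify the two aryl acetates; C3 is not affected, and C2, should it ionize, returns to the more stable trans arrangement.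

**Compound list**

1 | phloroglucinol (benzene-1,3,5-triol) | Oc1cc(O)cc(O)c1 | starting material
2 | 3-methylbutanoyl chloride (isovaleryl chloride) | CC(C)CC(Cl)=O | starting material
3 | 1-(2,4,6-trihydroxyphenyl)-3-methylbutan-1-one (phlorisovalerophenone) | CC(C)CC(=O)c1c(O)cc(O)cc1O | intermediate
4 | 1-bromo-3-methylbut-2-ene (prenyl bromide) | CC(C)=CCBr | starting material
5 | 3-methyl-1-[2,4,6-trihydroxy-3-(3-methylbut-2-en-1-yl)phenyl]butan-1-one | CC(C)CC(=O)c1c(O)cc(O)c(CC=C(C)C)c1O | intermediate
6 | 1-[2,4,6-triacetoxy-3-(3-methylbut-2-en-1-yl)phenyl]-3-methylbutan-1-one | CC(C)CC(=O)c1c(OC(C)=O)cc(OC(C)=O)c(CC=C(C)C)c1OC(C)=O | intermediate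
7 | 1-[2,6-diacetoxy-4-hydroxy-3-(3-methylbut-2-en-1-yl)phenyl]-3-methylbutan-1-one (free OH para to the ketone, ortho to the prenyl group) | CC(C)CC(=O)c1c(OC(C)=O)cc(O)c(CC=C(C)C)c1OC(C)=O | intermediate
8 | 2,4,6-trimethoxybenzene-1,3,5-tricarbaldehyde | COc1c(C=O)c(OC)c(C=O)c(OC)c1C=O | starting material
9 | O-aryl oxocarbenium ion from the C4–OH of 7 and one formyl group of 8 (counter-ion: chiral phosphoramide anion) | CC(C)CC(=O)c1c(OC(C)=O)cc([O+]=Cc2c(OC)c(C=O)c(OC)c(C=O)c2OC)c(CC=C(C)C)c1OC(C)=O | intermediate (not isolated)
10 | (2R,3S)-5,7-diacetoxy-2-(3,5-diformyl-2,4,6-trimethoxyphenyl)-6-(3-methylbutanoyl)-3-(prop-1-en-2-yl)chroman (2,3-trans) | CC(C)CC(=O)c1c(OC(C)=O)cc2c(c1OC(C)=O)C[C@@H](C(C)=C)[C@H](c1c(OC)c(C=O)c(OC)c(C=O)c1OC)O2 | intermediate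
11 | (2R,3S)-5,7-diacetoxy-2-(3,5-diformyl-2,4,6-trimethoxyphenyl)-3-isopropyl-6-(3-methylbutanoyl)chroman | CC(C)CC(=O)c1c(OC(C)=O)cc2c(c1OC(C)=O)C[C@@H](C(C)C)[C@H](c1c(OC)c(C=O)c(OC)c(C=O)c1OC)O2 | intermediate
12 | (2R,3S)-5,7-diacetoxy-2-(3,5-diformyl-2,4,6-trihydroxyphenyl)-3-isopropyl-6-(3-methylbutanoyl)chroman | CC(C)CC(=O)c1c(OC(C)=O)cc2c(c1OC(C)=O)C[C@@H](C(C)C)[C@H](c1c(O)c(C=O)c(O)c(C=O)c1O)O2 | intermediate (not isolated)
13 | 5-[(2R,3S)-5,7-dihydroxy-6-(3-methylbutanoyl)-3-(propan-2-yl)-3,4-dihydro-2H-chromen-2-yl]-2,4,6-trihydroxybenzene-1,3-dicarbaldehyde | CC(C)CC(=O)c1c(O)cc2c(c1O)C[C@@H](C(C)C)[C@H](c1c(O)c(C=O)c(O)c(C=O)c1O)O2 | target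

**Step count.** Total: 7 steps. Longest linear sequence: 7 steps (1 to 13; compound 8 enters in step 5).

**Steps most likely to fail**

Step 5 (proposed new method). The chiral anion may discriminate the two faces of the prenyl alkene poorly. The acid may also protonate the prenyl group and close it onto the phenol, or move the new double bond into the isopropylidene position and erase the C3 stereocentre. The fallback uses known chemistry and sets out from compounds 7 and 8. The cyclization is run without asymmetric induction under In(OTf)3 (10 mol %) in CH2Cl2 at 0 °C, the oxonium-ene conditions known for alkenols and aldehydes. This should give the racemic trans-chroman F1, trans by the same chair-like closure and by thermodynamic preference. The enantiomers are then separated by preparative HPLC on a chiral stationary phase (amylose tris(3,5-dimethylphenylcarbamate)). The (2R,3S)-enantiomer is compound 10, where the route is rejoined.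

Step 7. BBr3 may heterolyse the benzylic C2–O1 bond with capture of the cation by bromide, or may leave the methyl ether flanked by two formyl groups partly uncleaved. The fallback replaces methyl by benzyl protection, sets out from compound 7 and comes back at compound 12. Commercial 2,4,6-triformylphloroglucinol is O-benzylated (BnBr, K2CO3, DMF) to 2,4,6-tris(benzyloxy)benzene-1,3,5-tricarbaldehyde F2. F2 takes the place of 8 in the cyclization with 7 under the conditions of step 5 and should give the tribenzyl isopropenyl chroman F3. Hydrogenation over palladium on carbon (H2, EtOAc, rt) should saturate the alkene and cleave the three benzyl ethers in one operation to give diacetate 12, here isolated. K2CO3 in MeOH at 0 °C then removes the two acetates to give 13.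

Step 4. Thiolysis may be unselective, with loss of an acetate ortho to the ketone or double deacetylation. The fallback differentiates the phenols by silylation first, sets out from compound 5 and comes back at compound 7. TBSCl (1.0 equiv) and imidazole in CH2Cl2 at 0 °C should silylate the most acidic, non-chelated phenol para to the ketone to give the 4-O-silyl ether F4. Ac2O, pyridine and DMAP acetylate the two remaining phenols to give the silyl diacetate F5. HF·pyridine in THF at 0 °C removes the silyl group and gives 7.

**Further compounds**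

F1 | step 5 | racemic trans-5,7-diacetoxy-2-(3,5-diformyl-2,4,6-trimethoxyphenyl)-6-(3-methylbutanoyl)-3-(prop-1-en-2-yl)chroman (both enantiomers written) | CC(C)CC(=O)c1c(OC(C)=O)cc2c(c1OC(C)=O)C[C@@H](C(C)=C)[C@H](c1c(OC)c(C=O)c(OC)c(C=O)c1OC)O2.CC(C)CC(=O)c1c(OC(C)=O)cc2c(c1OC(C)=O)C[C@H](C(C)=C)[C@@H](c1c(OC)c(C=O)c(OC)c(C=O)c1OC)O2
F2 | step 7 | 2,4,6-tris(benzyloxy)benzene-1,3,5-tricarbaldehyde | O=Cc1c(OCc2ccccc2)c(C=O)c(OCc2ccccc2)c(C=O)c1OCc1ccccc1
F3 | step 7 | (2R,3S)-5,7-diacetoxy-2-[2,4,6-tris(benzyloxy)-3,5-diformylphenyl]-6-(3-methylbutanoyl)-3-(prop-1-en-2-yl)chroman | CC(C)CC(=O)c1c(OC(C)=O)cc2c(c1OC(C)=O)C[C@@H](C(C)=C)[C@H](c1c(OCc3ccccc3)c(C=O)c(OCc3ccccc3)c(C=O)c1OCc1ccccc1)O2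
F4 | step 4 | 1-[4-(tert-butyldimethylsilyloxy)-2,6-dihydroxy-3-(3-methylbut-2-en-1-yl)phenyl]-3-methylbutan-1-one | CC(C)CC(=O)c1c(O)cc(O[Si](C)(C)C(C)(C)C)c(CC=C(C)C)c1O
F5 | step 4 | 1-[2,6-diacetoxy-4-(tert-butyldimethylsilyloxy)-3-(3-methylbut-2-en-1-yl)phenyl]-3-methylbutan-1-one | CC(C)CC(=O)c1c(OC(C)=O)cc(O[Si](C)(C)C(C)(C)C)c(CC=C(C)C)c1OC(C)=O
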